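Readings and results stem from a simulated flask for an exercise; the scatter is artificial.

Two questions stand on this flask, in which reagent adds to substrate. One addition gives a mono adduct (single product or other mono adduct) and by-product, a second gives bis adduct and more by-product, and reagent can sit on by-product as idle adduct or turn into dormant form.

the same everywhere: substrate 0.71 M

| flask | reagent | remark | time |
|---|---|---|---|
| summer | 0.53 M | run made earlier |  |
| dawn | 2.1 M | run made earlier |  |
| flask | 1.06 M |  | 3.0 min |

| run | time / s | substrate / % | single product / % |
|---|---|---|---|
| summer | 10.0 | 43 | 23 |
| summer | 20.0 | 47 | 18 |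
| summer | 40.0 | 48 | 22 |
| summer | 60.0 | 43 | 20 |
| summer | 80.0 | 44 | 20 |
| summer | 120 | 45 | 19 |
| dawn | 20.0 | 0 | 0 |
| dawn | 40.0 | 2 | 1 |
| dawn | 50.0 | 0 | 0 |
| dawn | 80.0 | 0 | 1 |
| dawn | 90.0 | 0 | 0 |
| dawn | 120 | 1 | 0 |

(standard deviation of a reading: 2 percentage points)

- part of the substrate that has reacted at 3.0 min
- share of free reagent in free reagent and idle adduct together, at 3.0 min

- by-product is meant together with its idle adduct
- candidate steps: substrate + reagent -> single product + by-product; substrate + reagent -> other mono adduct + by-product; reagent + single product -> bis adduct + by-product; reagent + other mono adduct -> bis adduct + by-product; reagent + by-product <-> idle adduct; reagent <-> dormant form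
- the earlier runs do not show how much of reagent is bound; that part of a forecast is a guess

The summer readings are flat from 10.0 s, a time shorter than the flask's 3.0 min, so I treat the additions as over and reckon with the charge. One thing looks wrong at first: the flask holds 1.49 equivalents of reagent, more than its substrate, yet I expect substrate to survive. It clears if mono adducts take reagent as fast as substrate does. With a the fraction of substrate left, the equivalents spent are then 2(1 − a) + a ln a.

Summer's mean of 45.0% left, a reading, spends 0.741 of 0.746 charged. Their ratio, 0.992, is my spent share, the reagent turned into additions per reagent charged. Nearly all of summer's reagent is accounted for, so there it acts as the limiting reagent. The flask then has 1.48 equivalents to spend.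

The forecast gives 87% reacted (79% to 97%) and a share of 8% (0% to 40%): “Whatever survives is mostly idle adduct.” At the 13.0% left that it implies, my curve spends 1.47, so I hold the same conversion.

    substrate + reagent → single product + by-product (k = 1.33 M⁻¹ s⁻¹)
    substrate + reagent → other mono adduct + by-product (k = 0.737 M⁻¹ s⁻¹)
    reagent + single product → bis adduct + by-product (k = 2.89 M⁻¹ s⁻¹)
    reagent + other mono adduct → bis adduct + by-product (k = 0.799 M⁻¹ s⁻¹)
    reagent + by-product ⇌ idle adduct, settled at all times (K = 0.199 M⁻¹)
    reagent ⇌ dormant form (K = 0.630, k = 0.00635 s⁻¹)

The flask gives 89.0% reacted, inside the forecast's range, and a share of 82.6%, 75 percentage points above the forecast, taken among traces, with idle adduct at 5.09 × 10⁻⁶ M at 3.00 min. At the flask's 11% of substrate left, the curve spends 1.54, more than the 1.49 charged, so in this flask the curve runs high. The neighbour charged with 0.42 M of reagent holds 0.592 equivalents, so the spent share 0.992 gives it 0.587 to spend. That neighbour ends with 53.7% of its substrate left, where the curve spends 0.592.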